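**Plan**

- Numbering (elemane): ring C5–C10. C10 is quaternary (CH3-14 and the C1=C2 vinyl), C9 is CH2, C8 and C6 are carbinols, C7 carries C11(=C13)–C12O2Me, C5 carries C4(=C3)–C15H2OH.
- Retrosynthesis: first remove the O8 ester, the C12 ester (carbonylation of a C11 vinyl bromide) and the C15 hydroxyl (allylic oxidation of an isopropenyl group). Then cut ring bond C5–C6 by a retro carbonyl-ene reaction, then C7–C8 (aldol), then C9–C10 (allylic alkylation).
- Enabling feature: the 6-hydroxyl is homoallylic to the exocyclic C4=C3 methylene (C6(OH)–C5–C4=C3) and trans to it on a cyclohexane (C5–C10) whose substituents are all equatorial except the axial C10 methyl. An open-chain C6 aldehyde carrying a C5=C4 isopropylidene group is therefore the precursor.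
- Forward: the chain C5–C10 is grown from a C10 lactone, C7–C8 is joined by the aldol, and the only carbocycle (C5–C10) closes in step 12. Silyl and ester changes, C15 oxidation, C12 carbonylation and desilylation follow.
- Stereochemistry: C10 from the chiral palladium catalyst (step 1); C7 and C8 from the (R)-benzyloxazolidinone syn-aldol (step 8); C5 and C6 from the chair transition state of the ene closure (step 12).

Key step: step 12

Remark: 3-bromobut-3-enoic acid is taken as a catalogue compound (otherwise two steps from 2,3-dibromopropene by cyanide displacement and acid hydrolysis).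
Remark: the ligand antipode in step 1 is assigned by analogy with related vinyl epoxide alkylations; if the sense of induction proves opposite, the (S,S)-ligand is used.

**Route**

Step 1
Reactants: 1 2-methyl-2-vinyloxirane (isoprene monoxide, racemic); 2 dimethyl malonate
Product: 4 methyl (4R)-4-ethenyl-4-methyl-2-oxooxolane-3-carboxylate (C3 epimers), via hydroxy malonate 3 (not isolated)
Conditions: Pd2(dba)3·CHCl3 (1 mol %, zerovalent palladium), (R,R)-DACH-naphthyl bisphosphine ligand (3 mol %), CH2Cl2, rt; then DBU (10 mol %)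
Reagents that add atoms: none
Why: Palladium-catalysed asymmetric allylic alkylation of a vinyl epoxide (dynamic kinetic asymmetric transformation): both enantiomers of 1 are ionised and equilibrate by π–σ–π shifts, the liberated alkoxide deprotonates the malonate and steers it to the substituted allyl terminus, the chiral ligand sets the quaternary centre C10, and the γ-hydroxy diester should close to the lactone.

Step 2
Reactants: 4 methyl (4R)-4-ethenyl-4-methyl-2-oxooxolane-3-carboxylate
Product: 5 (4S)-4-ethenyl-4-methyloxolan-2-one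
Conditions: LiCl, H2O, DMSO, 150 °C
Reagents that add atoms: none
Why: Krapcho dealkoxycarbonylation of an α-carbomethoxy lactone; the quaternary centre is not involved, and the descriptor changes only through the priority rules.

Step 3
Reactants: 5 (4S)-4-ethenyl-4-methyloxolan-2-one
Product: 6 (3S)-3-(hydroxymethyl)-N-methoxy-N,3-dimethylpent-4-enamide
Conditions: MeNH(OMe)·HCl, Me3Al, CH2Cl2, 0 °C to rt; aqueous potassium sodium tartrate; used without delay
Reagents that add atoms: N,O-dimethylhydroxylamine hydrochloride, CNOC.Cl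
Why: Aluminium amide aminolysis of a lactone to the Weinreb amide should free the neopentyl C5 hydroxyl and store C8 at the acid level; prompt use avoids relactonisation.

Step 4
Reactants: 6 (3S)-3-(hydroxymethyl)-N-methoxy-N,3-dimethylpent-4-enamide
Product: 7 (3S)-3-formyl-N-methoxy-N,3-dimethylpent-4-enamide
Conditions: Dess–Martin periodinane, pyridine, CH2Cl2, 0 °C to rt
Reagents that add atoms: none
Why: Dess–Martin oxidation of a primary alcohol; the aldehyde is α-quaternary, so it cannot enolise and C10 is safe.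

Step 5
Reactants: 7 (3S)-3-formyl-N-methoxy-N,3-dimethylpent-4-enamide
Product: 8 (3S)-3-ethenyl-N-methoxy-N,3,5-trimethylhex-4-enamide
Conditions: i-PrPPh3I, n-BuLi, THF, 0 °C; then 7, −78 °C to rt
Reagents that add atoms: isopropyltriphenylphosphonium iodide, CC(C)[P+](c1ccccc1)(c1ccccc1)c1ccccc1.[I-]
Why: Wittig olefination with a non-stabilised ylide, which should take the aldehyde well before the Weinreb amide; the new C5=C4 alkene carries two identical methyl groups, so no alkene geometry arises.

Step 6
Reactants: 8 (3S)-3-ethenyl-N-methoxy-N,3,5-trimethylhex-4-enamide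
Product: 9 (3S)-3-ethenyl-3,5-dimethylhex-4-enal
Conditions: iBu2AlH, THF, −78 °C; aqueous potassium sodium tartrate
Reagents that add atoms: none
Why: Hydride reduction of a Weinreb amide stops at the aldehyde (C8); alkenes and the quaternary centre are untouched.

Step 7
Reactants: 10 (4R)-4-benzyl-1,3-oxazolidin-2-one; 11 3-bromobut-3-enoic acid
Product: 13 (4R)-4-benzyl-3-(3-bromobut-3-enoyl)-1,3-oxazolidin-2-one, via mixed pivalic anhydride 12 (not isolated)
Conditions: t-BuCOCl, Et3N, THF, −20 °C; then 10, LiCl, rt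
Reagents that add atoms: none
Why: N-acylation of the oxazolidinone through a mixed anhydride under weakly basic conditions, which should avoid isomerisation of the β,γ-unsaturated acyl group.

Step 8
Reactants: 13 (4R)-4-benzyl-3-(3-bromobut-3-enoyl)-1,3-oxazolidin-2-one; 9 (3S)-3-ethenyl-3,5-dimethylhex-4-enal
Product: 16 (4R)-4-benzyl-3-[(2R,3S,5S)-2-(1-bromoethenyl)-5-ethenyl-3-hydroxy-5,7-dimethyloct-6-enoyl]-1,3-oxazolidin-2-one, via boron enolate 14 (not isolated), via boron aldolate 15 (not isolated)
Conditions: Bu2BOTf, i-Pr2NEt, CH2Cl2, −78 to 0 °C; then 9, −78 to 0 °C; then pH 7 buffer, MeOH, 30% H2O2, 0 °C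
Reagents that add atoms: none
Why: Evans syn-aldol reaction: the (Z)-boron enolate reacts through a Zimmerman–Traxler chair on the face away from the benzyl group, which should set C7 (R) and C8 (S) under reagent control whatever the remote C10 centre.

Step 9
Reactants: 16 aldol adduct
Product: 17 (4R)-4-benzyl-3-[(2R,3S,5S)-2-(1-bromoethenyl)-5-ethenyl-5,7-dimethyl-3-[(triethylsilyl)oxy]oct-6-enoyl]-1,3-oxazolidin-2-one
Conditions: TESOTf, 2,6-lutidine, CH2Cl2, −78 °C
Reagents that add atoms: triethylsilyl trifluoromethanesulfonate, CC[Si](CC)(CC)OS(=O)(=O)C(F)(F)F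
Why: Silylation of the β-hydroxy imide blocks retro-aldol and gives a non-chelating O8 group for step 12.

Step 10
Reactants: 17 triethylsilyl ether
Product: 18 (2S,3S,5S)-2-(1-bromoethenyl)-5-ethenyl-5,7-dimethyl-3-[(triethylsilyl)oxy]oct-6-en-1-ol
Conditions: LiBH4, MeOH (1 equiv), THF, 0 °C
Reagents that add atoms: none
Why: Reductive cleavage of the N-acyloxazolidinone to the primary C6 alcohol; the vinyl bromide and alkenes are inert to borohydride, and no stereocentre is touched.

Step 11
Reactants: 18 primary alcohol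
Product: 19 (2R,3S,5S)-2-(1-bromoethenyl)-5-ethenyl-5,7-dimethyl-3-[(triethylsilyl)oxy]oct-6-enal
Conditions: Dess–Martin periodinane, pyridine, CH2Cl2, 0 °C; used at once
Reagents that add atoms: none
Why: Buffered Dess–Martin oxidation gives the C6 aldehyde without epimerising C7 or moving the β,γ-double bond.

Step 12
Reactants: 19 aldehyde
Product: 20 (1R,2S,3S,5S,6S)-6-(1-bromoethenyl)-3-ethenyl-3-methyl-2-(prop-1-en-2-yl)-5-[(triethylsilyl)oxy]cyclohexan-1-ol
Conditions: Me2AlCl (1.5 equiv), CH2Cl2, −78 to −20 °C; aqueous potassium sodium tartrate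
Reagents that add atoms: none
Why: The Lewis acid binds the C6 aldehyde, C5 of the trisubstituted C5=C4 alkene attacks the carbonyl carbon while a hydrogen of the methyl group trans to C10 passes to oxygen, so the C5–C6 bond, the 6-hydroxyl and the exocyclic C4=C3 methylene arise in one type 1 carbonyl-ene event. The closest known reaction type is the Lewis acid-mediated cyclisation of citronellal to isopulegol, here helped by the quaternary C10 (gem-disubstituent effect). The cyclohexane ring C5–C10 closes in a 6-exo-trig mode at the carbonyl carbon through a chair transition state. C5 is set by the alkenyl carbon C4 lying pseudo-equatorial, and C6 by the pseudo-equatorial aluminium-bound oxygen, which avoids a syn-diaxial clash with the axial C10 methyl; both follow from the preset centres C7, C8 and C10, whose bromovinyl, silyloxy and vinyl groups are all equatorial in this chair and all axial in the other. The step needs selectivity for the C5=C4 alkene over the vinyl and bromovinyl groups and no epimerisation at C7: only the trisubstituted alkene is nucleophilic enough and has allylic hydrogens within reach, the O8 silyl ether does not chelate, and low temperature with a proton-scavenging methylaluminium reagent protects the α-centre.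

Step 13
Reactants: 20 cyclohexanol
Product: 21 6-O-tert-butyldimethylsilyl ether of 20
Conditions: TBSOTf, 2,6-lutidine, CH2Cl2, 0 °C to rt
Reagents that add atoms: tert-butyldimethylsilyl trifluoromethanesulfonate, CC(C)(C)[Si](C)(C)OS(=O)(=O)C(F)(F)F
Why: The silyl triflate should silylate the hindered secondary 6-hydroxyl, which must stay masked during acylation and carbonylation.

Step 14
Reactants: 21 bis-silyl ether
Product: 22 8-hydroxy compound (6-O-TBS kept, TES removed)
Conditions: PPTS (cat.), MeOH/CH2Cl2, 0 °C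
Reagents that add atoms: none
Why: Acid-catalysed methanolysis removes the labile triethylsilyl ether much faster than the hindered tert-butyldimethylsilyl ether (selective desilylation).

Step 15
Reactants: 23 methyl 2-(hydroxymethyl)prop-2-enoate
Product: 24 methyl 2-{[(tert-butyldimethylsilyl)oxy]methyl}prop-2-enoate
Conditions: TBSCl, imidazole, CH2Cl2, 0 °C to rt
Reagents that add atoms: tert-butyldimethylsilyl chloride, CC(C)(C)[Si](C)(C)Cl
Why: Standard silylation of a primary allylic alcohol.

Step 16
Reactants: 24 silyl ether ester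
Product: 26 2-{[(tert-butyldimethylsilyl)oxy]methyl}prop-2-enoic acid, via lithium carboxylate 25 (not isolated)
Conditions: LiOH, THF/H2O, 0 °C; then 0.5 M HCl to pH 4, 0 °C
Reagents that add atoms: lithium hydroxide, [Li+].[OH-]
Why: Cold saponification of the methyl ester is faster than conjugate addition; brief mild acidification keeps the silyl ether.

Step 17
Reactants: 26 silyloxymethyl acrylic acid; 22 8-hydroxy compound
Product: 28 8-O-(2-{[(tert-butyldimethylsilyl)oxy]methyl}prop-2-enoyl) ester of 22, via mixed anhydride 27 (not isolated)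
Conditions: 2,4,6-Cl3C6H2COCl, Et3N, toluene, rt; then 22, DMAP, toluene, rt
Reagents that add atoms: none
Why: Yamaguchi esterification: the mixed anhydride, activated by DMAP, should acylate the hindered secondary 8-hydroxyl with retention at C8.

Step 18
Reactants: 28 ester
Product: 29 15-hydroxy derivative of 28 (isopropenyl group turned into 3-hydroxyprop-1-en-2-yl)
Conditions: SeO2 (0.5 equiv), t-BuOOH, CH2Cl2, 0 °C to rt, stopped before full conversion
Reagents that add atoms: selenium dioxide, O=[Se]=O (substoichiometric oxygen carrier); tert-butyl hydroperoxide, CC(C)(C)OO (terminal oxidant)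
Why: Selenium dioxide allylic hydroxylation (ene reaction then [2,3]-sigmatropic shift) should take the methyl group of the only electron-rich alkene with allylic hydrogens, the 1,1-disubstituted isopropenyl group: the C10 vinyl has no allylic hydrogen, the acrylate and bromovinyl alkenes are electron-poor, and the tertiary C5–H is disfavoured.

Step 19
Reactants: 29 allylic alcohol
Product: 30 6,4′-bis-O-tert-butyldimethylsilyl ether of the target (C12 methyl ester in place)
Conditions: Pd(PPh3)4 (10 mol %, zerovalent palladium), CO (1 atm), MeOH, Et3N, DMF, 60 °C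
Reagents that add atoms: carbon monoxide, [C-]#[O+]; methanol, CO
Why: Palladium-catalysed methoxycarbonylation of an alkenyl bromide (oxidative addition, CO insertion, methanolysis) turns the C11 bromovinyl group into the methyl acrylate; O6 is silylated, so no lactone can form, and the remote primary 15-hydroxyl cannot compete with the solvent methanol.

Step 20
Reactants: 30 bis-silyl ether
Product: 31 Elemacarmanin
Conditions: HF·pyridine, pyridine, THF, 0 °C to rt
Reagents that add atoms: none
Why: Buffered fluoride cleavage of both silyl ethers under weakly acidic, non-nucleophilic conditions should avoid acyl migration from O8 to O6, conjugate addition and lactonisation of the 6-hydroxy ester.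

**Compound list**

1 | 2-methyl-2-vinyloxirane (isoprene monoxide, racemic) | CC1(C=C)CO1 | starting material
2 | dimethyl malonate | COC(=O)CC(=O)OC | starting material
3 | dimethyl 2-[(2R)-1-hydroxy-2-methylbut-3-en-2-yl]malonate | COC(=O)C(C(=O)OC)[C@@](C)(C=C)CO | intermediate (not isolated)
4 | methyl (4R)-4-ethenyl-4-methyl-2-oxooxolane-3-carboxylate (C3 epimers) | COC(=O)C1C(=O)OC[C@]1(C)C=C | intermediate
5 | (4S)-4-ethenyl-4-methyloxolan-2-one | O=C1C[C@@](C)(C=C)CO1 | intermediate
6 | (3S)-3-(hydroxymethyl)-N-methoxy-N,3-dimethylpent-4-enamide | CON(C)C(=O)C[C@@](C)(C=C)CO | intermediate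
7 | (3S)-3-formyl-N-methoxy-N,3-dimethylpent-4-enamide | CON(C)C(=O)C[C@@](C)(C=C)C=O | intermediate
8 | (3S)-3-ethenyl-N-methoxy-N,3,5-trimethylhex-4-enamide | CON(C)C(=O)C[C@@](C)(C=C)C=C(C)C | intermediate
9 | (3S)-3-ethenyl-3,5-dimethylhex-4-enal | O=CC[C@@](C)(C=C)C=C(C)C | intermediate
10 | (4R)-4-benzyl-1,3-oxazolidin-2-one | O=C1N[C@H](Cc2ccccc2)CO1 | starting material
11 | 3-bromobut-3-enoic acid | OC(=O)CC(Br)=C | starting material
12 | 3-bromobut-3-enoic pivalic anhydride | C=C(Br)CC(=O)OC(=O)C(C)(C)C | intermediate (not isolated)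
13 | (4R)-4-benzyl-3-(3-bromobut-3-enoyl)-1,3-oxazolidin-2-one | C=C(Br)CC(=O)N1[C@H](Cc2ccccc2)COC1=O | intermediate
14 | (Z)-dibutylboron enolate of 13 | C=C(Br)/C=C(\OB(CCCC)CCCC)N1[C@H](Cc2ccccc2)COC1=O | intermediate (not isolated)
15 | dibutylboron aldolate of 16 | O=C1OC[C@@H](Cc2ccccc2)N1C(=O)[C@H](C(Br)=C)[C@@H](OB(CCCC)CCCC)C[C@@](C)(C=C)C=C(C)C | intermediate (not isolated)
16 | (4R)-4-benzyl-3-[(2R,3S,5S)-2-(1-bromoethenyl)-5-ethenyl-3-hydroxy-5,7-dimethyloct-6-enoyl]-1,3-oxazolidin-2-one | O=C1OC[C@@H](Cc2ccccc2)N1C(=O)[C@H](C(Br)=C)[C@@H](O)C[C@@](C)(C=C)C=C(C)C | intermediate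
17 | (4R)-4-benzyl-3-[(2R,3S,5S)-2-(1-bromoethenyl)-5-ethenyl-5,7-dimethyl-3-[(triethylsilyl)oxy]oct-6-enoyl]-1,3-oxazolidin-2-one | O=C1OC[C@@H](Cc2ccccc2)N1C(=O)[C@H](C(Br)=C)[C@@H](O[Si](CC)(CC)CC)C[C@@](C)(C=C)C=C(C)C | intermediate
18 | (2S,3S,5S)-2-(1-bromoethenyl)-5-ethenyl-5,7-dimethyl-3-[(triethylsilyl)oxy]oct-6-en-1-ol | OC[C@H](C(Br)=C)[C@@H](O[Si](CC)(CC)CC)C[C@@](C)(C=C)C=C(C)C | intermediate
19 | (2R,3S,5S)-2-(1-bromoethenyl)-5-ethenyl-5,7-dimethyl-3-[(triethylsilyl)oxy]oct-6-enal | O=C[C@H](C(Br)=C)[C@@H](O[Si](CC)(CC)CC)C[C@@](C)(C=C)C=C(C)C | intermediate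
20 | (1R,2S,3S,5S,6S)-6-(1-bromoethenyl)-3-ethenyl-3-methyl-2-(prop-1-en-2-yl)-5-[(triethylsilyl)oxy]cyclohexan-1-ol (elemane positions: 6α-OH, 8α-OTES, 7β-bromovinyl, 5β-isopropenyl, 10β-methyl, 10α-vinyl) | C=C[C@]1(C)C[C@H](O[Si](CC)(CC)CC)[C@@H](C(Br)=C)[C@H](O)[C@H]1C(C)=C | intermediate
21 | 6-O-tert-butyldimethylsilyl ether of 20 | C=C[C@]1(C)C[C@H](O[Si](CC)(CC)CC)[C@@H](C(Br)=C)[C@H](O[Si](C)(C)C(C)(C)C)[C@H]1C(C)=C | intermediate
22 | 8-hydroxy compound: 21 without the triethylsilyl group | C=C[C@]1(C)C[C@H](O)[C@@H](C(Br)=C)[C@H](O[Si](C)(C)C(C)(C)C)[C@H]1C(C)=C | intermediate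
23 | methyl 2-(hydroxymethyl)prop-2-enoate | COC(=O)C(=C)CO | starting material
24 | methyl 2-{[(tert-butyldimethylsilyl)oxy]methyl}prop-2-enoate | COC(=O)C(=C)CO[Si](C)(C)C(C)(C)C | intermediate
25 | lithium 2-{[(tert-butyldimethylsilyl)oxy]methyl}prop-2-enoate | [Li+].[O-]C(=O)C(=C)CO[Si](C)(C)C(C)(C)C | intermediate (not isolated)
26 | 2-{[(tert-butyldimethylsilyl)oxy]methyl}prop-2-enoic acid | OC(=O)C(=C)CO[Si](C)(C)C(C)(C)C | intermediate
27 | mixed anhydride of 26 with 2,4,6-trichlorobenzoic acid | C=C(CO[Si](C)(C)C(C)(C)C)C(=O)OC(=O)c1c(Cl)cc(Cl)cc1Cl | intermediate (not isolated)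
28 | 8-O-(2-{[(tert-butyldimethylsilyl)oxy]methyl}prop-2-enoyl) ester of 22 | C=C[C@]1(C)C[C@H](OC(=O)C(=C)CO[Si](C)(C)C(C)(C)C)[C@@H](C(Br)=C)[C@H](O[Si](C)(C)C(C)(C)C)[C@H]1C(C)=C | intermediate
29 | 15-hydroxy derivative of 28 | C=C[C@]1(C)C[C@H](OC(=O)C(=C)CO[Si](C)(C)C(C)(C)C)[C@@H](C(Br)=C)[C@H](O[Si](C)(C)C(C)(C)C)[C@H]1C(=C)CO | intermediate
30 | 6,4′-bis-O-tert-butyldimethylsilyl ether of Elemacarmanin | C=C[C@]1(C)C[C@H](OC(=O)C(=C)CO[Si](C)(C)C(C)(C)C)[C@@H](C(=C)C(=O)OC)[C@H](O[Si](C)(C)C(C)(C)C)[C@H]1C(=C)CO | intermediate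
31 | Elemacarmanin | C=C[C@]1(C)C[C@H](OC(=O)C(=C)CO)[C@@H](C(=C)C(=O)OC)[C@H](O)[C@H]1C(=C)CO | target

**Step count and risks**

Total step count: 20. Longest linear sequence: 17 (steps 1–6, 8–14, 17–20).

Steps most likely to fail:

1. Step 18. The allylic oxidation may be slow at the isopropenyl group, which is flanked by the O6 silyl ether and the quaternary C10, and may over-oxidise to the enal or erode the silyl ethers. The fallback sets out from 28 and comes back at 29. Ene-type chlorination of the isopropenyl group with Ca(OCl)2 and solid CO2 in CH2Cl2/H2O at 0 °C should give the allylic chloride F1. Displacement with HCO2Cs in DMF at rt should give the allylic formate F2. Methanolysis with KHCO3 in MeOH at 0 °C, which spares the acrylate ester, should return 29.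

2. Step 1. The malonate may attack the unsubstituted allyl terminus, or the enantioselectivity may be too low for this nucleophile. The fallback sets out from 1 and comes back at 5; it builds the quaternary carbon by a sigmatropic shift and resolves it classically.
   - Pd(PPh3)4-catalysed 1,4-opening of 1 with acetic acid should give (2E)-4-hydroxy-3-methylbut-2-en-1-yl acetate F3.
   - TBSCl/imidazole should give the silyl ether acetate F4, and K2CO3 in MeOH the allylic alcohol F5.
   - Johnson–Claisen rearrangement (MeC(OEt)3, cat. EtCO2H, 140 °C) should give the racemic quaternary ester F6, and TsOH in MeOH the racemic lactone F7.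
   - Opening with (S)-1-phenylethylamine and Me3Al should give two hydroxy amides. The (3S)-hydroxy amide F8 is separated from the (3R)-hydroxy amide F9 by chromatography or crystallisation and relactonised with aqueous H2SO4 in dioxane to 5.

3. Step 12. The Lewis acid may remove the O8 silyl group, cause β-elimination or C7 epimerisation of the aldehyde, or give incomplete control at C6. The fallback sets out from 18 and comes back at 20. PhSeCl-catalysed ene-chlorination of the isopropylidene group with N-chlorosuccinimide in CH2Cl2 should give the secondary allylic chloride F10 (C5 epimers). Dess–Martin oxidation should give the chloro aldehyde F11. CrCl2 (divalent chromium) in THF at 0 °C to rt should then close the same C5–C6 bond by intramolecular Nozaki–Hiyama allylation under neutral conditions, through the same all-equatorial chair, to give 20.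

**Further compounds**

F1 | step 18 | 15-chloro analogue of 28 (3-chloroprop-1-en-2-yl group at C5) | C=C[C@]1(C)C[C@H](OC(=O)C(=C)CO[Si](C)(C)C(C)(C)C)[C@@H](C(Br)=C)[C@H](O[Si](C)(C)C(C)(C)C)[C@H]1C(=C)CCl
F2 | step 18 | 15-O-formate of 29 | C=C[C@]1(C)C[C@H](OC(=O)C(=C)CO[Si](C)(C)C(C)(C)C)[C@@H](C(Br)=C)[C@H](O[Si](C)(C)C(C)(C)C)[C@H]1C(=C)COC=O
F3 | step 1 | (2E)-4-hydroxy-3-methylbut-2-en-1-yl acetate | CC(=O)OC/C=C(\C)CO
F4 | step 1 | (2E)-4-[(tert-butyldimethylsilyl)oxy]-3-methylbut-2-en-1-yl acetate | CC(=O)OC/C=C(\C)CO[Si](C)(C)C(C)(C)C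
F5 | step 1 | (2E)-4-[(tert-butyldimethylsilyl)oxy]-3-methylbut-2-en-1-ol | OC/C=C(\C)CO[Si](C)(C)C(C)(C)C
F6 | step 1 | ethyl 3-{[(tert-butyldimethylsilyl)oxy]methyl}-3-methylpent-4-enoate (racemic) | CCOC(=O)CC(C)(C=C)CO[Si](C)(C)C(C)(C)C
F7 | step 1 | 4-ethenyl-4-methyloxolan-2-one (racemic) | O=C1CC(C)(C=C)CO1
F8 | step 1 | (3S)-3-(hydroxymethyl)-3-methyl-N-[(1S)-1-phenylethyl]pent-4-enamide | C[C@H](NC(=O)C[C@@](C)(C=C)CO)c1ccccc1
F9 | step 1 | (3R)-3-(hydroxymethyl)-3-methyl-N-[(1S)-1-phenylethyl]pent-4-enamide | C[C@H](NC(=O)C[C@](C)(C=C)CO)c1ccccc1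
F10 | step 12 | (2S,3S,5S)-2-(1-bromoethenyl)-6-chloro-5-ethenyl-5,7-dimethyl-3-[(triethylsilyl)oxy]oct-7-en-1-ol (C6 epimers) | OC[C@H](C(Br)=C)[C@@H](O[Si](CC)(CC)CC)C[C@@](C)(C=C)C(Cl)C(C)=C
F11 | step 12 | (2R,3S,5S)-2-(1-bromoethenyl)-6-chloro-5-ethenyl-5,7-dimethyl-3-[(triethylsilyl)oxy]oct-7-enal (C6 epimers) | O=C[C@H](C(Br)=C)[C@@H](O[Si](CC)(CC)CC)C[C@@](C)(C=C)C(Cl)C(C)=C
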